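All runs were computed with made-up constants; the scatter is artificial.

Time is what I follow here: Sunday's flask is to be read at 4.8 min, and its close neighbour is Saturday's flask, charged a little leaner and read at the same time.

| setting | Wednesday's | Saturday's | Thursday's | Monday's | Sunday's |
|---|---|---|---|---|---|
| starting material | 0.300 M | 0.120 M | 0.300 M | 0.300 M | 0.150 M |
| reagent | 0.300 M | 0.120 M | 0.900 M | 0.300 M | 0.150 M |
| target |  |  |  | 0.0900 M |  |
| time |  |  |  |  | 4.8 min |

| run | time / min | [target] / M |
|---|---|---|
| Wednesday's run | 0.19 | 0.0137 |
| Wednesday's run | 0.30 | 0.0259 |
| Wednesday's run | 0.48 | 0.0346 |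
| Wednesday's run | 0.76 | 0.0485 |
| Wednesday's run | 1.2 | 0.0654 |
| Wednesday's run | 1.9 | 0.0864 |
| Wednesday's run | 3.0 | 0.1050 |
| Wednesday's run | 4.8 | 0.1170 |
| Saturday's run | 0.19 | 0.0012 |
| Saturday's run | 0.30 | 0.0030 |
| Saturday's run | 0.48 | 0.0047 |
| Saturday's run | 0.76 | 0.0039 |
| Saturday's run | 1.2 | 0.0090 |
| Saturday's run | 1.9 | 0.0094 |
| Saturday's run | 3.0 | 0.0117 |
| Saturday's run | 4.8 | 0.0184 |
| Thursday's run | 0.19 | 0.1042 |
| Thursday's run | 0.30 | 0.1387 |
| Thursday's run | 0.48 | 0.1807 |
| Thursday's run | 0.76 | 0.2129 |
| Thursday's run | 1.2 | 0.2326 |
| Thursday's run | 1.9 | 0.2394 |
| Thursday's run | 3.0 | 0.2250 |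
| Thursday's run | 4.8 | 0.1914 |
| Monday's run | 0.19 | 0.1031 |
| Monday's run | 0.30 | 0.1120 |
| Monday's run | 0.48 | 0.1218 |
| Monday's run | 0.76 | 0.1343 |
| Monday's run | 1.2 | 0.1459 |
| Monday's run | 1.9 | 0.1635 |
| Monday's run | 3.0 | 0.1774 |
| Monday's run | 4.8 | 0.1785 |

(scatter of a reading: 0.002 M)

- apparent order in [starting material] of the starting rate, round the charge of the Wednesday's run (the rate where two percent of its starting material have turned into target) (one fixed amount of target, the same in the runs compared)
- apparent order in [reagent] of the starting rate, round the charge of the Wednesday's run (the rate where two percent of its starting material have turned into target)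
- target in the Sunday's run at 4.8 min, as a share of the starting material charged

- Overall: starting material + reagent -> target.
- Constant volume, constant temperature.
- "The second partner" is reagent.
- An order is taken over about fifteen percent of the charge, up and down.

First I read the rate law. At 0.19 min, Thursday's first reading is 7.61 times Wednesday's, on a reagent charge larger by 3.00 times, so the order in c(reagent) reads 1.85, which I take as two. Wednesday's run at 0.76 min and Saturday's run at 4.8 min have made nearly the same share of their charges, 16.2% and 15.3%; Saturday's takes 6.32 times as long on a charge leaner by 2.50 times, so the total order reads about 3.01, which leaves about one for c(starting material), though Saturday's readings are weak.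

Now I freeze something. The overall equation takes one reagent per starting material, so with equal charges the two concentrations stay nearly equal. The rate is then k·c³, and 1/c² climbs steadily by two times k per minute. Wednesday's early reading of 0.0485 M at 0.76 min gives k = 3.09 L² mol⁻² min⁻¹.

I call two times k times the charge squared times the time the clock number, which for Sunday's flask is 0.668. The loss-free share turned is one minus one over the root of one plus the clock number. Saturday's clock number is 0.427. Sunday's charge is larger by only 1.25 times, but its clock number is larger by 1.56 times, since the charge enters squared. The loss-free shares are therefore 22.6% for Sunday's and 16.3% for Saturday's.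

Target also disappears late in Thursday's run, so I need a kept share, the target read over the loss-free target. Saturday's reads 0.941, roughly, given the scatter. Wednesday's, at clock number 2.67, reads 0.816. Sunday's clock number lies between them, so I take their mean and reckon 19.8%.

The forecast gives orders 0.95 and 1.9 and 17.5% for Sunday's flask, holding that “target is being lost, not inhibiting the reaction”. My figure is higher by 2.3 percentage points.

The flask gives orders 1.0 and 2.1, and 19.6% for Sunday's run, so the forecast's three numbers lie within their margins; its ground about target would fail if a run showed added target moving the rate far from Wednesday's, and Monday's rate reads 0.91 of Wednesday's at the same amount made.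

    starting material + 2 reagent → target + reagent (3.246 L² mol⁻² min⁻¹)
    target → decomposed product (0.05070 min⁻¹)
    target + reagent → side product (0.09780 L mol⁻¹ min⁻¹)

The loss of target with reagent makes little difference to Sunday's run. Against the loss-free 22.6%, Sunday's kept share is 0.871, above Wednesday's 0.816 and below Saturday's 0.941.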